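**The crossing.** Thursday's flask was to stand 15 d, 18.0 times longer than the 20.0 h at which its starting material read 0%, so when you asked for a quick number I answered from the end of the run.

| setting | Thursday's | flask |
|---|---|---|
| starting material | 0.34 M | 0.34 M |
| gas | 72 mM (held) | 72 mM (held) |
| remark | the very flask that is asked about, followed so far |  |
| time |  | 15 d |

- Thursday's (time / h: target / %, side product / %, starting material / %): 2.50: 21.6, 11.7, 66.8; 8.00: 53.9, 33.4, 14.9; 12.0: 58.5, 38.7, 2.3; 20.0: 59.6, 39.8, 0; 30.0: 58.5, 41.0, 0.5

(readings scatter by 0.5 percentage points)

- at the start none of the gas is in solution

1. how much target there is at 15 d, in percent of the starting material charged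
2. how much side product there is at 15 d, in percent of the starting material charged

**My reckoning.** Starting material read 0% at 20.0 h and 0.5% at 30.0 h, so I used those two readings. From them I took the closing share, the target's part of the two products at the end of the run (the overall selectivity), which is a reading with their scatter: 59.4%. The later target reading stood 1.1 percentage points below the earlier one, and that was 1.56 times the scatter of a difference of two readings, too little for me to call it a reaction. I therefore committed to 59.4% target and 40.6% side product.

**Your forecast.** The forecast said 42% target and 58% side product, reading the same drift as a “slow target-to-side-product conversion”. For target, my number stood 17 points above it.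

**What came.** The flask gave 59.5% target and 40.5% side product at 15 d.

    starting material + 2 partner → side product (k = 0.0191 L² mol⁻² s⁻¹)
    gas ⇌ partner, rate k2*(csat - [partner]) (kL = 4.56 × 10⁻⁴ s⁻¹)
    starting material + partner → target (k = 0.00107 L mol⁻¹ s⁻¹)

The scheme has no step leaving target, and the flask held 59.5% target at 7.50 d and 59.5% at 150 d. The neighbour, the same flask read at 10 d, stood 12.0 times past 20.0 h, so the closing share told 59.4% target and 40.6% side product for it. That neighbour held 59.5% target and 40.5% side product.

All runs were computed on assumed constants; the scatter is artificial.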